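A small charge of substrate, 0.045 M, shares a stirred flask with 1.80 equiv of coupling partner, and we follow how isomer of the product stands to target, all amounts as fractions of the substrate charged.

| flask | substrate | coupling partner | remark | time |
|---|---|---|---|---|
| zeta | 0.045 M | 1.8 equiv | the very flask that is asked about, followed so far |  |
| theta | 0.045 M | 3.6 equiv | run made earlier |  |
| flask | 0.045 M | 1.80 equiv |  | 20 min |

- zeta (time / min: isomer of the product / %, target / %): 0.833: 6.4, 9.5; 2.00: 11.9, 16.2; 4.00: 19.6, 22.8; 10.0: 28.1, 25.9
- theta (time / min: isomer of the product / %, target / %): 1.00: 13.4, 19.0; 2.50: 24.2, 31.3; 6.00: 31.4, 37.0; 15.0: 34.7, 36.7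

(each reading ± 1 percentage point)

- ratio of isomer of the product to target at 2.5 s
- ratio of isomer of the product to target at 50 s
- ratio of isomer of the product to target at 20 min

- in percentages every species weighs as the substrate in it: one side product counts as two
- reactions considered so far: substrate + coupling partner <-> target; substrate + coupling partner <-> isomer of the product; substrate <-> dormant form; substrate + target -> side product

*Why should the first ratio ignore the partner charge?* Target and isomer each form from one substrate and one partner, so while neither goes back, their rates stand in the ratio of two constants, whatever the amounts. The first readings agree: 0.674 in zeta and 0.705 in theta, with twice the partner, each ratio good to about 0.1. Pooling them gives the split, isomer formed per target formed, 0.695, a selectivity factor.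

*Then why does the ratio climb?* Substrate also consumes target, and no listed step consumes isomer that way. So I divide the split by the ratio and call this the standing share: how much of the target that the isomer's amount calls for still stands. In zeta it reads 0.808 at 4.00 min and 0.640 at 10.0 min.

*Your split comes from readings near one minute. Is it good at 2.5 s?* That is unproven, but I take the split for both early times. For 20 min I commit only to a ratio above the 1.08 read at 10.0 min, since the share was still falling.

The forecast gives 0.63, 0.67 and 1.27. Its early ratios “extrapolate smoothly to about 0.63 at zero time”, and its value at 50 s lies below my split, by less than the scatter.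

The flask gives 0.640, 0.691 and 1.33.

    substrate + coupling partner ⇌ target (K = 96.0 M⁻¹, k = 2.20 M⁻¹ min⁻¹)
    substrate + coupling partner ⇌ isomer of the product (K = 240 M⁻¹, k = 1.40 M⁻¹ min⁻¹)
    substrate ⇌ dormant form (K = 0.390, k = 2.30 min⁻¹)
    substrate + target → side product (k = 5.80 M⁻¹ min⁻¹)

The half-life of isomer for going back, 120 min, is longer than the 20 min of the flask, while target, made 2.88 times faster than used up, each step taken net, at 2.40 min, stands at 23.2% against 31.0% of isomer at the end, a standing share of 0.523. With 1.10 equiv of partner, the split again promises 0.695 at 50 s, and that neighbour gives 0.693; its ratio at 20 min is 1.68, a standing share of 0.414.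

(Readings and results are calculated with made-up constants, and the scatter is random.)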